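**Remark (assumption).** The target, 3-hydroxy-5,6,7,8-tetramethoxy-2-(4-methoxyphenyl)-4H-chromen-4-one, has no stereocentre and no stereogenic double bond. "Single enantiomer" therefore calls for no stereocontrol; the transient stereocentres of the route (in 8 and 10) are formed racemic and erased.

## Structural features

The target is an achiral flavonol: a chromen-4-one (benzene ring A fused through C4a–C8a to γ-pyrone ring C) with a 4-methoxyphenyl ring B at C2 and a free enolic hydroxyl at C3. Ring A is hexasubstituted: C5, C6, C7 and C8 each carry a methoxy group, C8a carries O1 and C4a carries the C4 carbonyl, so no C–H position is left for late substitution. There is no stereocentre. Fragile points are the C5 methoxy group peri to the C4 carbonyl (the first ether to fall to Lewis acids), the γ-pyrone ring (opened by hydroxide and nucleophilic bases) and the chelating C3 hydroxyl, which must stay distinct from four methyl ethers. The real difficulty is the pentaoxygenated, fully substituted ring A; the usual routes only move it into a hexasubstituted acetophenone that has to be built oxygen by oxygen. The key step exploits that C5–C6–C7–C8 are four contiguous oxygen-bearing carbons, i.e. the C4O4 skeleton of squaric acid, and that their substituents are pairwise alike (C5/C8 and C6/C7). Ring A is therefore made last, by thermal ring expansion of a squarate-derived 4-hydroxycyclobutenone attached to the finished 2-aryl-3-oxy-γ-pyrone; the local symmetry makes it irrelevant whether the four-carbon unit is attached at the future C4a or C8a.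

## Logic of the disconnections

**13 ⇒ 12.** The benzylic O–C bond on the C3 oxygen is cut. The C3 hydroxyl must be told apart from four methyl ethers, and only an orthogonal ether allows exhaustive methylation of ring A. The gain is a fully etherified chromone. The forward step must free the hydroxyl without a Lewis acid, because the C5 methoxy group is the most labile ether.

**12 ⇒ 11.** The two O–CH3 bonds at C5 and C8 are cut. These are exactly the oxygens that a cyclobutenone ring expansion delivers as free phenols, while C6 and C7 arrive methylated. The gain is a para-hydroquinone, the retron of that ring expansion. The forward step must alkylate a hydrogen-bonded C5 phenol and outrun oxidation to the quinone.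

**11 ⇒ 8 (key).** The C8–C8a bond of ring A is cut and C5 is reconnected to C8, so that ring A collapses to the four-membered ring of 8. All four oxygenated carbons of ring A are thereby traced to one C4O4 unit, and ring A disappears from the problem, leaving a monocyclic γ-pyrone. The forward step must open the four-membered ring with the hydroxyl outward, close onto the C5=C6 bond of the pyrone and aromatise.

**8 ⇒ 5 + 6.** The C4a–C5 bond (pyrone carbon to carbinol carbon) is cut as a carbonyl-addition retron. The gain is convergence: a small pyrone and a symmetrical four-carbon electrophile. The forward step needs a carbanion at a ring CH of 5 and a single 1,2-addition to 6; either CH of 5 would serve, because both adducts lead to 11.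

**5 ⇒ 3 + 4.** The C2–C1' bond between ring C and ring B is cut. This removes ring B as a commercial boronic acid. The forward step is a cross-coupling on a base-sensitive β-halo pyrone.

**3 ⇒ 2 ⇒ 1.** The benzyl O–C bond and then the C2–Br bond are cut. The free enolic hydroxyl of 1 directs the electrophile to the adjacent C2, so halogenation must precede etherification. The gain is a commercial pyrone that already holds the C3 oxygen and the C4 carbonyl of ring C. The forward steps need monobromination ortho to the hydroxyl.

## Other disconnections considered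

**Alternative 1:** The first plan that comes to mind cuts O1–C2 and the C3–O bond (after a C2–C3 aldol cut). Forward, acetophenone A1 (1-(2-hydroxy-3,4,5,6-tetramethoxyphenyl)ethanone) is condensed with the B-ring aldehyde to chalcone A2, and the key step is the Algar–Flynn–Oyamada oxidative cyclisation of A2 with alkaline hydrogen peroxide. The chosen plan is preferred for two reasons. All the difficulty of ring A is left inside A1, a hexasubstituted benzene that must be assembled by serial substitution and oxidation. And the methoxy group ortho to the carbonyl in A2 (the future C5 substituent) twists the enone, which is expected to bias the cyclisation toward the five-membered (aurone-type) mode.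

**Alternative 2:** Ring C is cut back to a five-membered ring. Forward, benzofuranone A3 (4,5,6,7-tetramethoxybenzofuran-3(2H)-one) is condensed to aurone A4 and brominated to dibromide A5, and the key step is the hydroxide-induced Auwers ring expansion of A5 to the flavonol. The plan passes the first test, but A3 is again a hexasubstituted benzene that must be made from a pentasubstituted phenol, so the ring-A problem is exported and not solved. Bromine would also have to choose the exocyclic alkene of A4 over two very electron-rich arenes, and the sequence is longer.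

**Alternative 3:** The C8–O bond is cut. Forward, the 5-hydroxyflavonol ether A6 (3-(benzyloxy)-5-hydroxy-6,7-dimethoxy-2-(4-methoxyphenyl)-4H-chromen-4-one) is hydroxylated para to the phenol, by Elbs persulfate oxidation or anodically, to give 11. A6 itself needs a complete conventional flavonol synthesis from a trioxygenated acetophenone, and the oxygens of ring A are then added one at a time. The chelated C5 phenolate is a weak nucleophile toward peroxydisulfate, and an anodic version would have to discriminate ring A from ring B and the benzyl ether. The chosen plan installs all four oxygenated carbons at once.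

Key step: step 5

## Route

Step 1
Reactants: 1 3-hydroxy-4H-pyran-4-one (pyromeconic acid)
Product: 2 2-bromo-3-hydroxy-4H-pyran-4-one
Conditions: NBS (1.0 equiv), MeCN, 0 °C to rt, dark
Reagents that add atoms: N-bromosuccinimide, O=C1CCC(=O)N1Br
Why: Electrophilic bromination of an enolic 3-hydroxy-γ-pyrone should occur at C2, the carbon ortho to the hydroxyl, which is where kojic-acid-type pyrones take up electrophiles; one equivalent of NBS limits dibromination.

Step 2
Reactants: 2 2-bromo-3-hydroxy-4H-pyran-4-one
Product: 3 3-(benzyloxy)-2-bromo-4H-pyran-4-one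
Conditions: BnBr, K2CO3, DMF, rt
Reagents that add atoms: benzyl bromide, BrCc1ccccc1
Why: Williamson etherification of the acidic enol; the benzyl ether masks the future C3 hydroxyl with a group orthogonal to methyl ethers and removes the acidic proton before palladium and organolithium chemistry.

Step 3
Reactants: 3 3-(benzyloxy)-2-bromo-4H-pyran-4-one; 4 (4-methoxyphenyl)boronic acid
Product: 5 3-(benzyloxy)-2-(4-methoxyphenyl)-4H-pyran-4-one
Conditions: Pd(PPh3)4 (5 mol %), K2CO3, 1,4-dioxane/H2O (5:1), 80 °C
Reagents that add atoms: none
Why: Suzuki–Miyaura coupling; the C2–Br bond is that of a β-halo enone (vinylogous acyl bromide) and should undergo oxidative addition readily, which sets the C2–C1' bond and brings in ring B.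

Step 4
Reactants: 5 3-(benzyloxy)-2-(4-methoxyphenyl)-4H-pyran-4-one; 6 3,4-dimethoxycyclobut-3-ene-1,2-dione (dimethyl squarate)
Product: 8 4-[5-(benzyloxy)-6-(4-methoxyphenyl)-4-oxo-4H-pyran-3-yl]-4-hydroxy-2,3-dimethoxycyclobut-2-en-1-one (racemic), via 5-lithio-γ-pyrone 7 (not isolated)
Conditions: LiTMP (from TMPH, n-BuLi), THF, −78 °C, 20 min; cannulated into 6 (1.3 equiv), THF, −78 °C; aq NH4Cl, −78 °C to rt
Reagents that add atoms: none
Why: Carbonyl-directed deprotonative lithiation at the α-carbonyl CH (C5) follows the known C3-lithiation of 2-arylchromones by lithium amides, and 1,2-addition of an organolithium to one carbonyl of a dialkyl squarate is the standard entry to 4-hydroxycyclobutenones. Inverse addition at −78 °C should suppress double addition and ring-opening elimination of 7. Lithiation at C6 instead would be inconsequential, since either adduct would give the same 11 in step 5; the carbinol stereocentre of 8 is racemic and is destroyed there.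

Step 5
Reactants: 8 4-[5-(benzyloxy)-6-(4-methoxyphenyl)-4-oxo-4H-pyran-3-yl]-4-hydroxy-2,3-dimethoxycyclobut-2-en-1-one
Product: 11 3-(benzyloxy)-5,8-dihydroxy-6,7-dimethoxy-2-(4-methoxyphenyl)-4H-chromen-4-one, via (Z)-dienylketene 9 (not isolated), via 8aH-chromene-4,8-dione tautomer 10 (not isolated)
Conditions: degassed p-xylene (0.02 M), 140 °C, Ar, 1–2 h
Reagents that add atoms: none
Why: Heating should open the strained cyclobutenone by conrotatory 4π electrocyclic cleavage of the C1–C4 bond; the hydroxyl, as a donor, rotates outward and the pyranonyl group inward, giving (Z)-dienylketene 9. Thermal disrotatory 6π electrocyclisation of 9 then joins the ketene carbon to pyrone C6 (the future C8–C8a bond) and closes ring A as the six-membered carbocycle of dienone 10. Enolisation of 10 at C8a–H gives the aromatic hydroquinone 11, and this aromatisation makes the cascade irreversible. The closest known reaction type is the Moore rearrangement of 4-aryl-, 4-heteroaryl- and 4-alkenyl-4-hydroxycyclobutenones to annulated hydroquinones. No stereocentre results: the carbinol carbon of 8 becomes sp2 on ring opening and C8a of 10 on tautomerisation. The step needs torquoselectivity, secured by the free hydroxyl, and closure onto the only adjacent π bond, C5=C6 of the pyrone, whose C6–H allows aromatisation. Site selectivity within ring A is no issue, because the OH/OMe/OMe/OH array is symmetric. The benzyl ether, ring B and the pyrone carbonyl have no thermal pathway at 140 °C; oxygen is excluded because 11 is oxidisable.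

Step 6
Reactants: 11 3-(benzyloxy)-5,8-dihydroxy-6,7-dimethoxy-2-(4-methoxyphenyl)-4H-chromen-4-one (crude, kept under Ar)
Product: 12 3-(benzyloxy)-5,6,7,8-tetramethoxy-2-(4-methoxyphenyl)-4H-chromen-4-one
Conditions: Me2SO4 (excess), K2CO3, acetone, reflux, Ar
Reagents that add atoms: dimethyl sulfate, COS(=O)(=O)OC
Why: Double Williamson O-methylation; the C8 phenol should react readily, and the hydrogen-bonded C5 phenol needs excess dimethyl sulfate at reflux, the standard of polymethoxyflavone chemistry. The benzyl ether keeps the C3 oxygen distinct.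

Step 7
Reactants: 12 3-(benzyloxy)-5,6,7,8-tetramethoxy-2-(4-methoxyphenyl)-4H-chromen-4-one
Product: 13 3-hydroxy-5,6,7,8-tetramethoxy-2-(4-methoxyphenyl)-4H-chromen-4-one (target)
Conditions: H2 (1 atm), 10% Pd/C, EtOAc/MeOH, rt
Reagents that add atoms: none
Why: Hydrogenolysis of the benzyl ether; the tetrasubstituted C2=C3 bond of the chromone and the aryl methyl ethers should be inert at 1 atm, and no Lewis acid touches the labile C5 methoxy group.

## Compound list

1 | 3-hydroxy-4H-pyran-4-one (pyromeconic acid) | O=c1ccocc1O | starting material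
2 | 2-bromo-3-hydroxy-4H-pyran-4-one | O=c1ccoc(Br)c1O | intermediate
3 | 3-(benzyloxy)-2-bromo-4H-pyran-4-one | O=c1ccoc(Br)c1OCc1ccccc1 | intermediate
4 | (4-methoxyphenyl)boronic acid | COc1ccc(B(O)O)cc1 | starting material
5 | 3-(benzyloxy)-2-(4-methoxyphenyl)-4H-pyran-4-one | COc1ccc(-c2occc(=O)c2OCc2ccccc2)cc1 | intermediate
6 | 3,4-dimethoxycyclobut-3-ene-1,2-dione (dimethyl squarate) | COC1=C(OC)C(=O)C1=O | starting material
7 | [5-(benzyloxy)-6-(4-methoxyphenyl)-4-oxo-4H-pyran-3-yl]lithium | COc1ccc(-c2occ([Li])c(=O)c2OCc2ccccc2)cc1 | intermediate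
8 | 4-[5-(benzyloxy)-6-(4-methoxyphenyl)-4-oxo-4H-pyran-3-yl]-4-hydroxy-2,3-dimethoxycyclobut-2-en-1-one (racemic) | COC1=C(OC)C(O)(c2coc(-c3ccc(OC)cc3)c(OCc3ccccc3)c2=O)C1=O | intermediate
9 | (3Z)-4-[5-(benzyloxy)-6-(4-methoxyphenyl)-4-oxo-4H-pyran-3-yl]-4-hydroxy-2,3-dimethoxybuta-1,3-dien-1-one (dienylketene) | O=C=C(OC)/C(OC)=C(/O)c1coc(-c2ccc(OC)cc2)c(OCc2ccccc2)c1=O | intermediate
10 | 3-(benzyloxy)-5-hydroxy-6,7-dimethoxy-2-(4-methoxyphenyl)-8aH-chromene-4,8-dione (racemic) | COC1=C(OC)C(O)=C2C(=O)C(OCc3ccccc3)=C(c3ccc(OC)cc3)OC2C1=O | intermediate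
11 | 3-(benzyloxy)-5,8-dihydroxy-6,7-dimethoxy-2-(4-methoxyphenyl)-4H-chromen-4-one | COc1ccc(-c2oc3c(O)c(OC)c(OC)c(O)c3c(=O)c2OCc2ccccc2)cc1 | intermediate
12 | 3-(benzyloxy)-5,6,7,8-tetramethoxy-2-(4-methoxyphenyl)-4H-chromen-4-one | COc1ccc(-c2oc3c(OC)c(OC)c(OC)c(OC)c3c(=O)c2OCc2ccccc2)cc1 | intermediate
13 | 3-hydroxy-5,6,7,8-tetramethoxy-2-(4-methoxyphenyl)-4H-chromen-4-one | COc1ccc(-c2oc3c(OC)c(OC)c(OC)c(OC)c3c(=O)c2O)cc1 | target

## Step count and risk

Total step count: 7. Longest linear sequence: 7 steps (1 to 13); 4 and 6 enter as commercial fragments.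

**Step 5 (key step).** After ring opening, the ketene may be captured by the neighbouring hydroxyl (lactonisation) if the pyranonyl group rotates outward, and the hydroquinone may be oxidised at 140 °C if traces of air are present. The fallback sets out from 8 and returns at 12. The tertiary alcohol is methylated first (MeI, Ag2O, K2CO3, MeCN) to 4-[5-(benzyloxy)-6-(4-methoxyphenyl)-4-oxo-4H-pyran-3-yl]-2,3,4-trimethoxycyclobut-2-en-1-one F1, in which lactonisation is structurally impossible. Thermolysis of F1 in p-xylene should give 3-(benzyloxy)-8-hydroxy-5,6,7-trimethoxy-2-(4-methoxyphenyl)-4H-chromen-4-one F2, a monophenol that is far less oxidisable and already carries the C5 methyl ether. Methylation of the unchelated C8 phenol (MeI, K2CO3, DMF) gives 12.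

**Step 4.** The α-lithiated vinylogous ester 7 may fragment by ring-opening elimination (the C5–Li bond lies anti to the C6–O1 bond), may add to unlithiated 5, or the squarate may take up a second equivalent. The fallback sets out from 5 and returns at 8. Iodination at C5 (I2, CAN, MeCN) gives 3-(benzyloxy)-5-iodo-2-(4-methoxyphenyl)-4H-pyran-4-one F3. Iodine–magnesium exchange (i-PrMgCl·LiCl, THF, −40 °C) gives the more covalent and regiodefined [5-(benzyloxy)-6-(4-methoxyphenyl)-4-oxo-4H-pyran-3-yl]magnesium chloride F4, which is added to 6 at −78 to −40 °C and quenched with aqueous NH4Cl to give 8.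

**Step 1.** Site control of the bromination (C2 against C5/C6, overbromination) may be poor, and the C2–Br bond, a vinylogous acyl bromide, may be lost to nucleophiles in steps 2 and 3. The fallback builds the pyrone with ring B in place by furan dearomatisation; it sets out from 4 and returns at 5.
- Rhodium-catalysed 1,2-addition of 4 to commercial furfural gives (furan-2-yl)(4-methoxyphenyl)methanol F5.
- Achmatowicz rearrangement (NBS, NaHCO3, THF/H2O, 0 °C) gives 6-hydroxy-2-(4-methoxyphenyl)-2H-pyran-3(6H)-one F6.
- Acetalisation (CH(OMe)3, BF3·OEt2) gives 6-methoxy-2-(4-methoxyphenyl)-2H-pyran-3(6H)-one F7.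
- Nucleophilic epoxidation (H2O2, NaOH, MeOH, 0 °C) gives 2-methoxy-4-(4-methoxyphenyl)-3,7-dioxabicyclo[4.1.0]heptan-5-one F8.
- Hot aqueous H2SO4 converts F8, in the manner of the maltol process, into 3-hydroxy-2-(4-methoxyphenyl)-4H-pyran-4-one F9.
- Benzylation (BnBr, K2CO3, DMF) gives 5.

F5 to F8 are racemic or diastereomeric mixtures whose stereocentres vanish in F9.

**Step 6.** Under base the hydroquinone may be oxidised to the quinone before the slow, hydrogen-bonded C5 phenol is alkylated. The fallback sets out from 11 and returns at 12. The oxidation is completed on purpose (Ag2O, CH2Cl2) to the stable, purifiable 3-(benzyloxy)-6,7-dimethoxy-2-(4-methoxyphenyl)-4H-chromene-4,5,8-trione F10. One-pot reductive methylation (Na2S2O4, Bu4NBr, Me2SO4, aq KOH/THF, 0 °C to rt, Ar) then gives 12.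

## Further compounds

F1 | step 5 | 4-[5-(benzyloxy)-6-(4-methoxyphenyl)-4-oxo-4H-pyran-3-yl]-2,3,4-trimethoxycyclobut-2-en-1-one (racemic) | COC1=C(OC)C(OC)(c2coc(-c3ccc(OC)cc3)c(OCc3ccccc3)c2=O)C1=O
F2 | step 5 | 3-(benzyloxy)-8-hydroxy-5,6,7-trimethoxy-2-(4-methoxyphenyl)-4H-chromen-4-one | COc1ccc(-c2oc3c(O)c(OC)c(OC)c(OC)c3c(=O)c2OCc2ccccc2)cc1
F3 | step 4 | 3-(benzyloxy)-5-iodo-2-(4-methoxyphenyl)-4H-pyran-4-one | COc1ccc(-c2occ(I)c(=O)c2OCc2ccccc2)cc1
F4 | step 4 | [5-(benzyloxy)-6-(4-methoxyphenyl)-4-oxo-4H-pyran-3-yl]magnesium chloride | COc1ccc(-c2occ([Mg]Cl)c(=O)c2OCc2ccccc2)cc1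
F5 | step 1 | (furan-2-yl)(4-methoxyphenyl)methanol (racemic) | COc1ccc(C(O)c2ccco2)cc1
F6 | step 1 | 6-hydroxy-2-(4-methoxyphenyl)-2H-pyran-3(6H)-one (mixture of diastereomers) | COc1ccc(C2OC(O)C=CC2=O)cc1
F7 | step 1 | 6-methoxy-2-(4-methoxyphenyl)-2H-pyran-3(6H)-one (mixture of diastereomers) | COc1ccc(C2OC(OC)C=CC2=O)cc1
F8 | step 1 | 2-methoxy-4-(4-methoxyphenyl)-3,7-dioxabicyclo[4.1.0]heptan-5-one (mixture of diastereomers) | COc1ccc(C2OC(OC)C3OC3C2=O)cc1
F9 | step 1 | 3-hydroxy-2-(4-methoxyphenyl)-4H-pyran-4-one | COc1ccc(-c2occc(=O)c2O)cc1
F10 | step 6 | 3-(benzyloxy)-6,7-dimethoxy-2-(4-methoxyphenyl)-4H-chromene-4,5,8-trione | COC1=C(OC)C(=O)c2oc(-c3ccc(OC)cc3)c(OCc3ccccc3)c(=O)c2C1=O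
A1 | alternative 1 | 1-(2-hydroxy-3,4,5,6-tetramethoxyphenyl)ethan-1-one | CC(=O)c1c(O)c(OC)c(OC)c(OC)c1OC
A2 | alternative 1 | (E)-1-(2-hydroxy-3,4,5,6-tetramethoxyphenyl)-3-(4-methoxyphenyl)prop-2-en-1-one | COc1ccc(/C=C/C(=O)c2c(O)c(OC)c(OC)c(OC)c2OC)cc1
A3 | alternative 2 | 4,5,6,7-tetramethoxybenzofuran-3(2H)-one | O=C1COc2c(OC)c(OC)c(OC)c(OC)c12
A4 | alternative 2 | (Z)-4,5,6,7-tetramethoxy-2-(4-methoxybenzylidene)benzofuran-3(2H)-one | COc1ccc(/C=C2\Oc3c(OC)c(OC)c(OC)c(OC)c3C2=O)cc1
A5 | alternative 2 | 2-bromo-2-[bromo(4-methoxyphenyl)methyl]-4,5,6,7-tetramethoxybenzofuran-3(2H)-one (racemic, mixture of diastereomers) | COc1ccc(C(Br)C2(Br)Oc3c(OC)c(OC)c(OC)c(OC)c3C2=O)cc1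
A6 | alternative 3 | 3-(benzyloxy)-5-hydroxy-6,7-dimethoxy-2-(4-methoxyphenyl)-4H-chromen-4-one | COc1ccc(-c2oc3cc(OC)c(OC)c(O)c3c(=O)c2OCc2ccccc2)cc1
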